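Ring A, the hexasubstituted trihydroxyphenyl ring, alternates oxygen-bearing carbons (C2, C4, C6) with carbon-bearing ones (propanoyl on C1, methyl on C3, bridge CH2 on C5). A Danheiser benzannulation maps onto this alternation. A 3-ethoxycyclobutenone that already carries the ring B benzyl group on its alkene carbon supplies C1, C2, C5 and C6, and 1-(triisopropylsiloxy)propyne supplies C3 and C4. One thermal operation forms C2–C3, C4–C5 and C1–C2 and closes ring A. It leaves the three ring A oxygens in three different states (free phenol, silyl ether, ethyl ether) and C1 as the only CH, ready for the propanoyl group. Ring B comes from 2,4,6-trimethoxytoluene.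

Key step: step 7

Remark: ketene is not sold, so it is assumed to be generated from acetone in a ketene lamp and passed as a gas into step 5; atom labels follow ring A (C1 propanoyl, C2 OH, C3 methyl, C4 OH, C5 bridge, C6 OH) and ring B (C1′ bridge, C2′ OH, C3′ propanoyl, C4′ OH, C5′ methyl, C6′ OMe).

Step 1
Reactants: 1 2,4,6-trimethoxytoluene
Product: 3 2,4,6-trimethoxy-3-methylbenzaldehyde, via aryl iminium salt 2 (not isolated)
Conditions: POCl3, DMF, 0 → 50 °C; then ice-water
Reagents that add atoms: N,N-dimethylformamide CN(C)C=O; water O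
Why: Vilsmeier–Haack formylation, in which the chloroiminium electrophile attacks one of the two equivalent, strongly activated free positions of 1 and the iminium salt 2 so formed resists a second attack until it is hydrolysed on work-up.

Step 2
Reactants: 3 2,4,6-trimethoxy-3-methylbenzaldehyde
Product: 4 (2,4,6-trimethoxy-3-methylphenyl)methanol
Conditions: NaBH4, MeOH/THF, 0 °C
Reagents that add atoms: none
Why: Borohydride reduction of an aryl aldehyde to the benzylic alcohol, with no other reducible group present.

Step 3
Reactants: 4 (2,4,6-trimethoxy-3-methylphenyl)methanol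
Product: 5 2-(bromomethyl)-1,3,5-trimethoxy-4-methylbenzene
Conditions: PBr3 (0.4 equiv), Et2O, −20 °C; cold aq. NaHCO3 wash; used crude at once
Reagents that add atoms: phosphorus tribromide BrP(Br)Br
Why: Conversion of a benzylic alcohol into its bromide through the phosphite ester, run cold and taken on without purification because this electron-rich benzylic bromide ionises easily.

Step 4
Reactants: 5 2-(bromomethyl)-1,3,5-trimethoxy-4-methylbenzene; 6 ethoxyacetylene
Product: 8 2-(3-ethoxyprop-2-yn-1-yl)-1,3,5-trimethoxy-4-methylbenzene, via lithium ethoxyacetylide 7 (not isolated)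
Conditions: 6 (1.5 equiv), n-BuLi, THF, −78 °C; then 5, DMPU, −78 → 0 °C
Reagents that add atoms: none
Why: SN2 C-alkylation of a lithium alkoxyacetylide by a reactive benzylic bromide in THF/DMPU, the standard entry to 1-alkoxy-1-alkynes, with the bromide added to excess acetylide so that it should be consumed before it can self-condense.

Step 5
Reactants: 8 2-(3-ethoxyprop-2-yn-1-yl)-1,3,5-trimethoxy-4-methylbenzene
Product: 9 3-ethoxy-2-[(2,4,6-trimethoxy-3-methylphenyl)methyl]cyclobut-2-en-1-one
Conditions: ketene gas, CH2Cl2, −20 → 0 °C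
Reagents that add atoms: ketene C=C=O
Why: Thermal [2+2] cycloaddition of ketene to an ynol ether, whose nucleophilic benzyl-bearing carbon bonds to the ketene carbonyl carbon, so that the ethoxy group ends on C3 and the benzyl group on C2 of the cyclobutenone.

Step 6
Reactants: 10 ethyl acetate
Product: 13 triisopropyl(prop-1-yn-1-yloxy)silane, via dibromo enolate 11 (not isolated), via lithium ynolate 12 (not isolated)
Conditions: CH2Br2, LiTMP, THF, −78 °C; 10; n-BuLi, −78 → 20 °C; TIPSCl, −78 → 0 °C
Reagents that add atoms: dibromomethane BrCBr; chlorotriisopropylsilane CC(C)[Si](Cl)(C(C)C)C(C)C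
Why: Kowalski ester homologation stopped at the ynolate, in which dibromomethyllithium adds to the ester, enolate 11 undergoes bromine–lithium exchange and carbenoid rearrangement to ynolate 12, and the bulky silyl chloride traps it on oxygen.

Step 7
Reactants: 9 3-ethoxy-2-[(2,4,6-trimethoxy-3-methylphenyl)methyl]cyclobut-2-en-1-one; 13 triisopropyl(prop-1-yn-1-yloxy)silane
Product: 18 5-ethoxy-2-methyl-3-(triisopropylsilyloxy)-4-[(2,4,6-trimethoxy-3-methylphenyl)methyl]phenol, via vinylketene 14 (not isolated), via vinylcyclobutenone 15 (not isolated), via dienylketene 16 (not isolated), via cyclohexadienone 17 (not isolated)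
Conditions: 13 (1.5 equiv), toluene, 80 then 110 °C, sealed tube
Reagents that add atoms: none
Why: Heating should open 9 by four-electron electrocyclic cleavage of its C1–C4 bond (cyclobutenone numbering) to vinylketene 14, whose ketene unit adds [2+2] to 13 to give vinylcyclobutenone 15; this opens again to dienylketene 16, which closes to dienone 17 and tautomerises to phenol 18. The closest known reaction is the Danheiser benzannulation of cyclobutenones with siloxyalkynes, which gives resorcinol mono-silyl ethers. Ring A is closed by thermal six-electron electrocyclization of 16 (bond C1–C2, ring A numbering), the [2+2] step having already made C2–C3 and C4–C5. No stereocentre remains, since the quaternary carbon of 15 is flattened on ring opening. The step needs one orientation in the ketene–alkyne addition, and the oxygen polarisation of 13 secures it: its electron-rich methyl-bearing carbon attacks the electrophilic ketene carbonyl carbon, which puts methyl next to the new hydroxyl and the siloxy group one carbon further on. An excess of 13 keeps the ketene from being consumed by the product phenol.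

Step 8
Reactants: 18 5-ethoxy-2-methyl-3-(triisopropylsilyloxy)-4-[(2,4,6-trimethoxy-3-methylphenyl)methyl]phenol
Product: 19 1-[2-ethoxy-6-hydroxy-5-methyl-4-(triisopropylsilyloxy)-3-[(2,4,6-trimethoxy-3-methyl-5-propanoylphenyl)methyl]phenyl]propan-1-one
Conditions: EtCOCl (3 equiv), TiCl4 (3.5 equiv), CH2Cl2, −40 → 0 °C
Reagents that add atoms: propanoyl chloride CCC(Cl)=O
Why: Friedel–Crafts acylation, in which each ring offers exactly one unsubstituted carbon (flanked by two oxygen substituents and para to a third), so both should be propanoylated, while the ring A phenol ends as the titanium chelate of the new ortho-hydroxy ketone and is kept from O-acylation.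

Step 9
Reactants: 19 1-[2-ethoxy-6-hydroxy-5-methyl-4-(triisopropylsilyloxy)-3-[(2,4,6-trimethoxy-3-methyl-5-propanoylphenyl)methyl]phenyl]propan-1-one
Product: 20 1-[3-[(2,4-dihydroxy-6-methoxy-5-methyl-3-propanoylphenyl)methyl]-2,6-dihydroxy-5-methyl-4-(triisopropylsilyloxy)phenyl]propan-1-one
Conditions: BCl3 (8 equiv), CH2Cl2, −78 °C → rt; aq. work-up
Reagents that add atoms: none
Why: Chelation-directed ether cleavage, in which boron held between a ketone oxygen and a flanking ether oxygen delivers chloride to the alkyl group; as each ketone can turn to either neighbour, excess reagent should remove the ethyl group on O6 and the methyl groups on O2′ and O4′ and leave the non-chelating O6′ methyl ether and the hindered silyl ether.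

Step 10
Reactants: 20 1-[3-[(2,4-dihydroxy-6-methoxy-5-methyl-3-propanoylphenyl)methyl]-2,6-dihydroxy-5-methyl-4-(triisopropylsilyloxy)phenyl]propan-1-one
Product: 21 1-[3-[(2,4-dihydroxy-6-methoxy-5-methyl-3-propanoylphenyl)methyl]-2,4,6-trihydroxy-5-methylphenyl]propan-1-one
Conditions: HF·pyridine, THF, 0 °C → rt
Reagents that add atoms: none
Why: Fluoride cleavage of the aryl silyl ether with an acidic fluoride source, chosen because methylene-bridged acylphloroglucinols scramble under basic conditions.

Compound list
1 | 2,4,6-trimethoxytoluene | Cc1c(OC)cc(OC)cc1OC | starting material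
2 | [(2,4,6-trimethoxy-3-methylphenyl)methylidene]dimethylammonium dichlorophosphate | C[N+](C)=Cc1c(OC)cc(OC)c(C)c1OC.[O-]P(=O)(Cl)Cl | intermediate
3 | 2,4,6-trimethoxy-3-methylbenzaldehyde | O=Cc1c(OC)cc(OC)c(C)c1OC | intermediate
4 | (2,4,6-trimethoxy-3-methylphenyl)methanol | OCc1c(OC)cc(OC)c(C)c1OC | intermediate
5 | 2-(bromomethyl)-1,3,5-trimethoxy-4-methylbenzene | BrCc1c(OC)cc(OC)c(C)c1OC | intermediate
6 | ethoxyacetylene | CCOC#C | starting material
7 | lithium ethoxyacetylide | [Li]C#COCC | intermediate
8 | 2-(3-ethoxyprop-2-yn-1-yl)-1,3,5-trimethoxy-4-methylbenzene | CCOC#CCc1c(OC)cc(OC)c(C)c1OC | intermediate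
9 | 3-ethoxy-2-[(2,4,6-trimethoxy-3-methylphenyl)methyl]cyclobut-2-en-1-one | CCOC1=C(Cc2c(OC)cc(OC)c(C)c2OC)C(=O)C1 | intermediate
10 | ethyl acetate | CCOC(C)=O | starting material
11 | lithium 1,1-dibromoprop-1-en-2-olate | [Li]OC(C)=C(Br)Br | intermediate
12 | lithium prop-1-yn-1-olate | [Li]OC#CC | intermediate
13 | triisopropyl(prop-1-yn-1-yloxy)silane | CC#CO[Si](C(C)C)(C(C)C)C(C)C | intermediate
14 | 3-ethoxy-2-[(2,4,6-trimethoxy-3-methylphenyl)methyl]buta-1,3-dien-1-one | C=C(OCC)C(Cc1c(OC)cc(OC)c(C)c1OC)=C=O | intermediate
15 | 4-(1-ethoxyethenyl)-2-methyl-3-(triisopropylsilyloxy)-4-[(2,4,6-trimethoxy-3-methylphenyl)methyl]cyclobut-2-en-1-one (racemic, transient quaternary centre) | O=C1C(C)=C(O[Si](C(C)C)(C(C)C)C(C)C)C1(Cc2c(OC)cc(OC)c(C)c2OC)C(OCC)=C | intermediate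
16 | (3E)-5-ethoxy-2-methyl-3-(triisopropylsilyloxy)-4-[(2,4,6-trimethoxy-3-methylphenyl)methyl]hexa-1,3,5-trien-1-one (ketene carbon and ethoxyvinyl group cis across C3=C4) | O=C=C(C)/C(O[Si](C(C)C)(C(C)C)C(C)C)=C(/Cc1c(OC)cc(OC)c(C)c1OC)C(OCC)=C | intermediate
17 | 5-ethoxy-2-methyl-3-(triisopropylsilyloxy)-4-[(2,4,6-trimethoxy-3-methylphenyl)methyl]cyclohexa-2,4-dien-1-one | O=C1CC(OCC)=C(Cc2c(OC)cc(OC)c(C)c2OC)C(O[Si](C(C)C)(C(C)C)C(C)C)=C1C | intermediate
18 | 5-ethoxy-2-methyl-3-(triisopropylsilyloxy)-4-[(2,4,6-trimethoxy-3-methylphenyl)methyl]phenol | CCOc1cc(O)c(C)c(O[Si](C(C)C)(C(C)C)C(C)C)c1Cc1c(OC)cc(OC)c(C)c1OC | intermediate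
19 | 1-[2-ethoxy-6-hydroxy-5-methyl-4-(triisopropylsilyloxy)-3-[(2,4,6-trimethoxy-3-methyl-5-propanoylphenyl)methyl]phenyl]propan-1-one | CCC(=O)c1c(O)c(C)c(O[Si](C(C)C)(C(C)C)C(C)C)c(Cc2c(OC)c(C(=O)CC)c(OC)c(C)c2OC)c1OCC | intermediate
20 | 1-[3-[(2,4-dihydroxy-6-methoxy-5-methyl-3-propanoylphenyl)methyl]-2,6-dihydroxy-5-methyl-4-(triisopropylsilyloxy)phenyl]propan-1-one | CCC(=O)c1c(O)c(C)c(O[Si](C(C)C)(C(C)C)C(C)C)c(Cc2c(O)c(C(=O)CC)c(O)c(C)c2OC)c1O | intermediate
21 | 1-[3-[(2,4-dihydroxy-6-methoxy-5-methyl-3-propanoylphenyl)methyl]-2,4,6-trihydroxy-5-methylphenyl]propan-1-one (no stereocentre) | CCC(=O)c1c(O)c(C)c(O)c(Cc2c(O)c(C(=O)CC)c(O)c(C)c2OC)c1O | target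

Total step count: 10. Longest linear sequence: 9 steps (steps 1 to 5, then 7 to 10); step 6 is the one-step side branch to 13.

Steps most likely to fail

Step 7. The alkoxy group makes the cyclobutenone a vinylogous ester, so its ring opening may need temperatures at which the siloxyalkyne degrades. The ketene may also be diverted into acylating the product phenol or into oligomers. The fallback gives up the benzannulation and makes the bridge last from two finished rings. It sets out from 1 and comes back at 21. Friedel–Crafts propanoylation of 1 (EtCOCl, SnCl4, CH2Cl2) gives 1-(2,4,6-trimethoxy-3-methylphenyl)propan-1-one F1. Exhaustive demethylation with BBr3 gives 1-(2,4,6-trihydroxy-3-methylphenyl)propan-1-one F2, the ring A unit. One equivalent of Me2SO4 with K2CO3 in acetone methylates the most acidic hydroxyl, the one para to the ketone, and gives 1-(2,6-dihydroxy-4-methoxy-3-methylphenyl)propan-1-one F3, the ring B unit. Mannich aminomethylation of its single free position (CH2O, Me2NH) gives 1-[3-[(dimethylamino)methyl]-2,6-dihydroxy-4-methoxy-5-methylphenyl]propan-1-one F4. Heating F4 with F2 releases an ortho-quinone methide that alkylates the one free carbon of F2 and gives 21.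

Step 9. Once boron sits in a phenoxide–ketone chelate, the second ether flanking that ketone loses chelation assistance, so cleavage may stop half-way on both rings. Forcing it may also strip the twisted O6′ methyl ether or cut the methylene bridge. The fallback removes the need for selectivity. It sets out from 19 and comes back at 21. BBr3 in excess cleaves all four alkyl ethers and the silyl ether and gives bis(2,4,6-trihydroxy-3-methyl-5-propanoylphenyl)methane F5, whose two rings are identical. Mono-O-methylation with a slight deficit of Me2SO4 and K2CO3 in acetone should go to the most acidic hydroxyl, the one para to a ketone, and on either ring this gives 21. Over-methylated material is separated and unreacted F5 is recycled.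

Step 4. The benzylic bromide 5 can ionise and alkylate the free ring position of a second molecule faster than the acetylide displaces bromide, which leads to oligomers. The fallback avoids any benzylic halide. It sets out from aldehyde 3 (with 6) and comes back at 9. Compound 6 and ketene give 3-ethoxycyclobut-2-en-1-one F6, and dilute aqueous acid hydrolyses it to cyclobutane-1,3-dione F7. Knoevenagel condensation of F7 with 3, with in situ transfer hydrogenation by a Hantzsch ester under L-proline catalysis (reductive alkylation of a cyclic 1,3-dione), gives 3-hydroxy-2-[(2,4,6-trimethoxy-3-methylphenyl)methyl]cyclobut-2-en-1-one F8. O-Ethylation of this vinylogous acid (EtOH, HC(OEt)3, cat. TsOH) gives 9.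

Further compounds
F1 | step 7 | 1-(2,4,6-trimethoxy-3-methylphenyl)propan-1-one | CCC(=O)c1c(OC)cc(OC)c(C)c1OC
F2 | step 7 | 1-(2,4,6-trihydroxy-3-methylphenyl)propan-1-one | CCC(=O)c1c(O)cc(O)c(C)c1O
F3 | step 7 | 1-(2,6-dihydroxy-4-methoxy-3-methylphenyl)propan-1-one | CCC(=O)c1c(O)cc(OC)c(C)c1O
F4 | step 7 | 1-[3-[(dimethylamino)methyl]-2,6-dihydroxy-4-methoxy-5-methylphenyl]propan-1-one | CCC(=O)c1c(O)c(CN(C)C)c(OC)c(C)c1O
F5 | step 9 | bis(2,4,6-trihydroxy-3-methyl-5-propanoylphenyl)methane | CCC(=O)c1c(O)c(C)c(O)c(Cc2c(O)c(C(=O)CC)c(O)c(C)c2O)c1O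
F6 | step 4 | 3-ethoxycyclobut-2-en-1-one | CCOC1=CC(=O)C1
F7 | step 4 | cyclobutane-1,3-dione | O=C1CC(=O)C1
F8 | step 4 | 3-hydroxy-2-[(2,4,6-trimethoxy-3-methylphenyl)methyl]cyclobut-2-en-1-one | OC1=C(Cc2c(OC)cc(OC)c(C)c2OC)C(=O)C1
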